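**Strategy.** The plan rests on opening ring C of the flavanonol at the C3–C4 bond. C3 (acetoxy) and C4 (ketone) are neighbouring oxygenated carbons, so both oxygens can come from a C3=C4 alkene. C2 carries only O1 and ring B and can be set beforehand as an acyclic aryl 1-arylallyl ether. Ring-closing metathesis then joins a vinyl group on ring A (at C4a) to the vinyl group of that ether, giving the 2H-chromene with C2 intact in one operation. The precursor is a fully benzyl-protected 2-vinylphenyl (S)-1-arylallyl ether; dihydroxylation anti to the C2 aryl group, benzylic oxidation, acetylation and hydrogenolysis finish the target.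

Key step: step 11

Assumption: the (Sa,S,S) antipode of the BINOL-derived bis(1-phenylethyl)phosphoramidite is taken as the one that directs oxygen nucleophiles to the face of the aryl-bearing allyl terminus giving the (S) ether; if the sense were the reverse, the antipodal ligand would be used with no other change.

Remark on descriptors: C2 keeps its geometry from step 10 to the target. It is S in the allyl ether and the chromene and R from the diol onwards only because C3, once oxygenated, outranks ring B.

**Route**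

Step 1
Reactants: 1 methyl 3,5-dihydroxy-4-methoxybenzoate
Product: 2 methyl 3,5-bis(benzyloxy)-4-methoxybenzoate
Conditions: BnBr (2.3 equiv), K2CO3, DMF, 60 °C
Reagents that add atoms: benzyl bromide, BrCc1ccccc1
Why: Williamson ether synthesis, in which both phenoxides formed by K2CO3 are alkylated by the primary benzylic bromide while the methyl ester and the methyl ether are untouched.

Step 2
Reactants: 2 methyl 3,5-bis(benzyloxy)-4-methoxybenzoate
Product: 3 [3,5-bis(benzyloxy)-4-methoxyphenyl]methanol
Conditions: LiAlH4, THF, 0 °C to rt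
Reagents that add atoms: none
Why: Hydride reduction of an ester to the primary alcohol with LiAlH4 is general and leaves aryl benzyl and methyl ethers intact.

Step 3
Reactants: 3 [3,5-bis(benzyloxy)-4-methoxyphenyl]methanol
Product: 4 3,5-bis(benzyloxy)-4-methoxybenzaldehyde
Conditions: activated MnO2 (10 equiv), CH2Cl2, rt
Reagents that add atoms: none
Why: MnO2 oxidation is selective for benzylic alcohols and stops at the aldehyde, so over-oxidation to the acid is avoided.

Step 4
Reactants: 4 3,5-bis(benzyloxy)-4-methoxybenzaldehyde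
Product: 6 3,5-bis(benzyloxy)-4-methoxyphenol, via 3,5-bis(benzyloxy)-4-methoxyphenyl formate 5 (not isolated)
Conditions: mCPBA, CH2Cl2, 0 °C to rt; aq. NaHCO3/Na2S2O3 wash; then K2CO3 (cat.), MeOH, rt
Reagents that add atoms: mCPBA, O=C(OO)c1cccc(Cl)c1
Why: Baeyer–Villiger (Dakin-type) oxidation, in which the electron-rich aryl group with its para methoxy donor migrates to oxygen to give the aryl formate, which mild methanolysis cleaves to the phenol without touching the benzyl ethers.

Step 5
Reactants: 6 3,5-bis(benzyloxy)-4-methoxyphenol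
Product: 7 2,4-bis(benzyloxy)-6-hydroxy-3-methoxybenzaldehyde
Conditions: MgCl2 (2 equiv), Et3N (4 equiv), (CH2O)n (6 equiv), MeCN, reflux
Reagents that add atoms: paraformaldehyde (as formaldehyde), C=O
Why: Magnesium phenoxide-directed ortho-formylation (Casnati–Skattebøl reaction) delivers formaldehyde only ortho to the phenol, the para position being blocked by OMe and the two ortho positions being equivalent by symmetry, and the hydroxymethyl stage is oxidised in the flask by excess formaldehyde.

Step 6
Reactants: 7 2,4-bis(benzyloxy)-6-hydroxy-3-methoxybenzaldehyde; 8 methyltriphenylphosphonium bromide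
Product: 10 3,5-bis(benzyloxy)-2-ethenyl-4-methoxyphenol, via methylenetriphenylphosphorane 9 (not isolated)
Conditions: 8 (2.5 equiv), KOtBu (2.4 equiv), THF, 0 °C to rt; used promptly, cold and dark
Reagents that add atoms: none
Why: Wittig methylenation of an unprotected salicylaldehyde with excess non-stabilised ylide (one equivalent is spent on the phenol) is an established way to 2-vinylphenols.

Step 7
Reactants: 11 4-(benzyloxy)benzaldehyde; 12 triethyl phosphonoacetate
Product: 14 ethyl (E)-3-[4-(benzyloxy)phenyl]prop-2-enoate, via sodium triethyl phosphonoacetate carbanion 13 (not isolated)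
Conditions: NaH, THF, 0 °C; then 11, 0 °C to rt
Reagents that add atoms: none
Why: Horner–Wadsworth–Emmons olefination of an aromatic aldehyde with a stabilised phosphonate carbanion gives the (E)-cinnamate through the thermodynamically controlled elimination.

Step 8
Reactants: 14 ethyl (E)-3-[4-(benzyloxy)phenyl]prop-2-enoate
Product: 15 (E)-3-[4-(benzyloxy)phenyl]prop-2-en-1-ol
Conditions: i-Bu2AlH (2.5 equiv), CH2Cl2, −78 to 0 °C; aq. potassium sodium tartrate (KNaC4H4O6)
Reagents that add atoms: none
Why: i-Bu2AlH effects clean 1,2-reduction of an α,β-unsaturated ester to the allylic alcohol without touching the alkene geometry or the benzyl ether.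

Step 9
Reactants: 15 (E)-3-[4-(benzyloxy)phenyl]prop-2-en-1-ol
Product: 16 (E)-3-[4-(benzyloxy)phenyl]prop-2-en-1-yl methyl carbonate
Conditions: ClCO2Me, pyridine, CH2Cl2, 0 °C
Reagents that add atoms: methyl chloroformate, COC(Cl)=O
Why: Acylation of the primary allylic alcohol with a chloroformate gives the linear allylic carbonate, the standard electrophile for iridium-catalysed allylic substitution.

Step 10
Reactants: 10 3,5-bis(benzyloxy)-2-ethenyl-4-methoxyphenol; 16 (E)-3-[4-(benzyloxy)phenyl]prop-2-en-1-yl methyl carbonate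
Product: 17 1,3-bis(benzyloxy)-5-{[(1S)-1-[4-(benzyloxy)phenyl]prop-2-en-1-yl]oxy}-4-ethenyl-2-methoxybenzene
Conditions: [Ir(cod)Cl]2 (2 mol%), (Sa,S,S)-phosphoramidite from (S)-BINOL and bis[(S)-1-phenylethyl]amine (4 mol%), n-PrNH2 pre-activation, K3PO4, THF, rt to 40 °C
Reagents that add atoms: none
Why: Iridium-catalysed asymmetric allylic etherification, in which the cyclometallated iridium–phosphoramidite catalyst ionises the linear carbonate with loss of CO2 to an allyl iridium complex and the phenoxide of 10 attacks the aryl-bearing terminus from outside the metal, so that the branched ether forms and the single ligand antipode fixes the new centre as S (the future 2R centre).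

Step 11
Reactants: 17 1,3-bis(benzyloxy)-5-{[(1S)-1-[4-(benzyloxy)phenyl]prop-2-en-1-yl]oxy}-4-ethenyl-2-methoxybenzene
Product: 18 (2S)-5,7-bis(benzyloxy)-2-[4-(benzyloxy)phenyl]-6-methoxy-2H-chromene
Conditions: second-generation Grubbs catalyst (H2IMes)(PCy3)Cl2Ru=CHPh (5 mol%), 1,4-benzoquinone (10 mol%), CH2Cl2 (0.01 M), 35 °C, dark; then ethyl vinyl ether; product kept cold and dark and used at once
Reagents that add atoms: none
Why: Ring-closing olefin metathesis through the metallacyclobutane mechanism: the ruthenium benzylidene first exchanges with the less hindered, non-conjugated vinyl group of the allyl ether, the new alkylidene adds across the ring A styrene in a [2+2] step, and cycloreversion of the ruthenacyclobutane releases ethene and the ring. The closest known reaction type is the ring-closing metathesis of 2-vinylphenyl allyl ethers to 2H-chromenes. Ring C closes as a six-membered ring by intramolecular metathesis of two terminal alkenes held ortho to each other on ring A through O1, which leaves the new C3=C4 bond endocyclic and necessarily cis. No stereocentre forms, and C2 is a spectator that keeps its S descriptor. The selectivity needed is ring closure ahead of double-bond migration in the allyl ether and ahead of ionisation or electrocyclic opening at the doubly activated C2–O1 bond. The ortho arrangement of the two alkenes makes closure fast, while the neutral catalyst, the benzoquinone hydride trap, the moderate temperature and the exclusion of light guard C2.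

Step 12
Reactants: 18 (2S)-5,7-bis(benzyloxy)-2-[4-(benzyloxy)phenyl]-6-methoxy-2H-chromene
Product: 19 (2R,3S,4S)-5,7-bis(benzyloxy)-2-[4-(benzyloxy)phenyl]-6-methoxy-3,4-dihydro-2H-chromene-3,4-diol
Conditions: OsO4 (3 mol%), NMO (1.5 equiv), acetone–THF–H2O, 0 °C to rt; aq. Na2SO3
Reagents that add atoms: OsO4 (catalytic carrier of both oxygens), O=[Os](=O)(=O)=O; N-methylmorpholine N-oxide, C[N+]1([O-])CCOCC1; water, O
Why: Catalytic syn-dihydroxylation, in which OsO4 adds to the electron-rich C3=C4 bond on the face opposite the C2 aryl group and so gives the 2,3-trans-3,4-cis diol, setting C3 from the C2 centre.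

Step 13
Reactants: 19 (2R,3S,4S)-5,7-bis(benzyloxy)-2-[4-(benzyloxy)phenyl]-6-methoxy-3,4-dihydro-2H-chromene-3,4-diol
Product: 20 (2R,3R)-5,7-bis(benzyloxy)-2-[4-(benzyloxy)phenyl]-3-hydroxy-6-methoxy-2,3-dihydro-4H-chromen-4-one
Conditions: activated MnO2 (20 equiv), CH2Cl2, rt
Reagents that add atoms: none
Why: Chemoselective benzylic oxidation, in which MnO2 oxidises only the C4 hydroxyl activated by the trioxygenated ring A to the aryl ketone and leaves the non-benzylic C3 hydroxyl and its configuration untouched.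

Step 14
Reactants: 20 (2R,3R)-5,7-bis(benzyloxy)-2-[4-(benzyloxy)phenyl]-3-hydroxy-6-methoxy-2,3-dihydro-4H-chromen-4-one
Product: 21 (2R,3R)-5,7-bis(benzyloxy)-2-[4-(benzyloxy)phenyl]-6-methoxy-4-oxo-3,4-dihydro-2H-chromen-3-yl acetate
Conditions: Ac2O, pyridine, DMAP (cat.), CH2Cl2, 0 °C
Reagents that add atoms: acetic anhydride, CC(=O)OC(C)=O
Why: O-Acylation meets a single free hydroxyl (C3–OH), and the mild base and low temperature avoid enolisation of the C4 ketone, so the trans 2R,3R relationship is kept.

Step 15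
Reactants: 21 (2R,3R)-5,7-bis(benzyloxy)-2-[4-(benzyloxy)phenyl]-6-methoxy-4-oxo-3,4-dihydro-2H-chromen-3-yl acetate
Product: 22 (2R,3R)-5,7-dihydroxy-2-(4-hydroxyphenyl)-6-methoxy-4-oxo-3,4-dihydro-2H-chromen-3-yl acetate (6-methoxyaromadendrin 3-O-acetate)
Conditions: H2 (1 atm), 10% Pd/C, EtOAc–THF, rt
Reagents that add atoms: none
Why: Catalytic hydrogenolysis should cleave the three O-benzyl ethers much faster than it attacks the cyclic C2–O1 ether, the hydrogen-bonded C4 ketone or the acetate, so the three phenols are freed in one neutral operation.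

**Compound list**

1 | methyl 3,5-dihydroxy-4-methoxybenzoate | COC(=O)c1cc(O)c(OC)c(O)c1 | starting material
2 | methyl 3,5-bis(benzyloxy)-4-methoxybenzoate | COC(=O)c1cc(OCc2ccccc2)c(OC)c(OCc2ccccc2)c1 | intermediate
3 | [3,5-bis(benzyloxy)-4-methoxyphenyl]methanol | OCc1cc(OCc2ccccc2)c(OC)c(OCc2ccccc2)c1 | intermediate
4 | 3,5-bis(benzyloxy)-4-methoxybenzaldehyde | O=Cc1cc(OCc2ccccc2)c(OC)c(OCc2ccccc2)c1 | intermediate
5 | 3,5-bis(benzyloxy)-4-methoxyphenyl formate | O=COc1cc(OCc2ccccc2)c(OC)c(OCc2ccccc2)c1 | intermediate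
6 | 3,5-bis(benzyloxy)-4-methoxyphenol | Oc1cc(OCc2ccccc2)c(OC)c(OCc2ccccc2)c1 | intermediate
7 | 2,4-bis(benzyloxy)-6-hydroxy-3-methoxybenzaldehyde | O=Cc1c(O)cc(OCc2ccccc2)c(OC)c1OCc1ccccc1 | intermediate
8 | methyltriphenylphosphonium bromide | C[P+](c1ccccc1)(c1ccccc1)c1ccccc1.[Br-] | starting material
9 | methylenetriphenylphosphorane | C=P(c1ccccc1)(c1ccccc1)c1ccccc1 | intermediate
10 | 3,5-bis(benzyloxy)-2-ethenyl-4-methoxyphenol | C=Cc1c(O)cc(OCc2ccccc2)c(OC)c1OCc1ccccc1 | intermediate
11 | 4-(benzyloxy)benzaldehyde | O=Cc1ccc(OCc2ccccc2)cc1 | starting material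
12 | triethyl phosphonoacetate | CCOC(=O)CP(=O)(OCC)OCC | starting material
13 | sodium triethyl phosphonoacetate carbanion | [Na+].CCOC(=O)[CH-]P(=O)(OCC)OCC | intermediate
14 | ethyl (E)-3-[4-(benzyloxy)phenyl]prop-2-enoate | CCOC(=O)/C=C/c1ccc(OCc2ccccc2)cc1 | intermediate
15 | (E)-3-[4-(benzyloxy)phenyl]prop-2-en-1-ol | OC/C=C/c1ccc(OCc2ccccc2)cc1 | intermediate
16 | (E)-3-[4-(benzyloxy)phenyl]prop-2-en-1-yl methyl carbonate | COC(=O)OC/C=C/c1ccc(OCc2ccccc2)cc1 | intermediate
17 | 1,3-bis(benzyloxy)-5-{[(1S)-1-[4-(benzyloxy)phenyl]prop-2-en-1-yl]oxy}-4-ethenyl-2-methoxybenzene | COc1c(OCc3ccccc3)cc(O[C@@H](C=C)c2ccc(OCc3ccccc3)cc2)c(C=C)c1OCc1ccccc1 | intermediate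
18 | (2S)-5,7-bis(benzyloxy)-2-[4-(benzyloxy)phenyl]-6-methoxy-2H-chromene | COc1c(OCc3ccccc3)cc2c(c1OCc1ccccc1)C=C[C@@H](c1ccc(OCc3ccccc3)cc1)O2 | intermediate
19 | (2R,3S,4S)-5,7-bis(benzyloxy)-2-[4-(benzyloxy)phenyl]-6-methoxy-3,4-dihydro-2H-chromene-3,4-diol | COc1c(OCc3ccccc3)cc2c(c1OCc1ccccc1)[C@H](O)[C@H](O)[C@@H](c1ccc(OCc3ccccc3)cc1)O2 | intermediate
20 | (2R,3R)-5,7-bis(benzyloxy)-2-[4-(benzyloxy)phenyl]-3-hydroxy-6-methoxy-2,3-dihydro-4H-chromen-4-one | COc1c(OCc3ccccc3)cc2c(c1OCc1ccccc1)C(=O)[C@H](O)[C@@H](c1ccc(OCc3ccccc3)cc1)O2 | intermediate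
21 | (2R,3R)-5,7-bis(benzyloxy)-2-[4-(benzyloxy)phenyl]-6-methoxy-4-oxo-3,4-dihydro-2H-chromen-3-yl acetate | COc1c(OCc3ccccc3)cc2c(c1OCc1ccccc1)C(=O)[C@H](OC(C)=O)[C@@H](c1ccc(OCc3ccccc3)cc1)O2 | intermediate
22 | (2R,3R)-5,7-dihydroxy-2-(4-hydroxyphenyl)-6-methoxy-4-oxo-3,4-dihydro-2H-chromen-3-yl acetate | COc1c(O)cc2c(c1O)C(=O)[C@H](OC(C)=O)[C@@H](c1ccc(O)cc1)O2 | target

**Step count**

Total: 15 steps. Longest linear sequence: 12 steps (steps 1–6, then 10–15); steps 7–9 form the convergent side arm.

**Steps most likely to fail**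

Step 10. The electron-rich 2-vinylphenol may be lost to oligomerisation or C-allylation under the basic conditions. A slow etherification would also let the branched ether re-ionise at its p-alkoxybenzylic carbon, eroding branched selectivity and enantiopurity. The fallback removes the styrene from the nucleophile and changes the order of events. It sets out from 7, whose phenoxide is allylated with carbonate 16 under the same iridium–phosphoramidite catalysis to give 2,4-bis(benzyloxy)-6-{[(1S)-1-[4-(benzyloxy)phenyl]prop-2-en-1-yl]oxy}-3-methoxybenzaldehyde F1. Wittig methylenation of the aldehyde with ylide 9 (from 8, KOtBu, THF, 0 °C) then comes back to the route at 17.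

Step 11. Ring closure onto the doubly ortho-substituted styrene may stall, which would leave room for ruthenium hydride-driven double-bond migration in the allyl ether. The C2 configuration may also leak away through ionisation or reversible electrocyclic opening of the electron-rich chromene. The fallback abandons the alkene route to ring C and closes it by C2–O1 bond formation from a chalcone epoxide; it sets out from 7 and comes back at 20, bypassing 17–19.
- The phenol of 7 is protected (MOMCl, i-Pr2NEt, CH2Cl2) as 2,4-bis(benzyloxy)-3-methoxy-6-(methoxymethoxy)benzaldehyde F2.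
- Addition of MeMgBr (THF, 0 °C) gives 1-[2,4-bis(benzyloxy)-3-methoxy-6-(methoxymethoxy)phenyl]ethan-1-ol F3.
- Oxidation with activated MnO2 gives 1-[2,4-bis(benzyloxy)-3-methoxy-6-(methoxymethoxy)phenyl]ethan-1-one F4.
- Claisen–Schmidt condensation with aldehyde 11 (KOH, EtOH) gives (2E)-1-[2,4-bis(benzyloxy)-3-methoxy-6-(methoxymethoxy)phenyl]-3-[4-(benzyloxy)phenyl]prop-2-en-1-one F5.
- Juliá–Colonna epoxidation (poly-L-leucine, urea–H2O2, DBU, THF) should give [2,4-bis(benzyloxy)-3-methoxy-6-(methoxymethoxy)phenyl][(2R,3S)-3-[4-(benzyloxy)phenyl]oxiran-2-yl]methanone F6.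
- HCl in MeOH–THF removes the acetal, and the freed phenol opens the epoxide at the benzylic carbon with inversion, giving the trans (2R,3R) hydroxy ketone 20.

Step 13. MnO2 may cleave the cis-1,2-diol oxidatively, or the oxidation of the hindered C4 hydroxyl next to the C5 benzyloxy group may stop short. The fallback avoids oxidising a free glycol by reversing the order of acetylation and oxidation. It sets out from 19, whose more accessible C3 hydroxyl is acetylated selectively (AcCl, 2,4,6-collidine, CH2Cl2, −78 °C) to (2R,3S,4S)-5,7-bis(benzyloxy)-2-[4-(benzyloxy)phenyl]-4-hydroxy-6-methoxy-3,4-dihydro-2H-chromen-3-yl acetate F7. Oxidation of the remaining C4 hydroxyl with Dess–Martin periodinane (NaHCO3, CH2Cl2) comes back to the route at 21.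

**Further compounds**

F1 | step 10 | 2,4-bis(benzyloxy)-6-{[(1S)-1-[4-(benzyloxy)phenyl]prop-2-en-1-yl]oxy}-3-methoxybenzaldehyde | O=Cc1c(O[C@@H](C=C)c2ccc(OCc3ccccc3)cc2)cc(OCc2ccccc2)c(OC)c1OCc1ccccc1
F2 | step 11 | 2,4-bis(benzyloxy)-3-methoxy-6-(methoxymethoxy)benzaldehyde | O=Cc1c(OCOC)cc(OCc2ccccc2)c(OC)c1OCc1ccccc1
F3 | step 11 | 1-[2,4-bis(benzyloxy)-3-methoxy-6-(methoxymethoxy)phenyl]ethan-1-ol (racemic) | CC(O)c1c(OCOC)cc(OCc2ccccc2)c(OC)c1OCc1ccccc1
F4 | step 11 | 1-[2,4-bis(benzyloxy)-3-methoxy-6-(methoxymethoxy)phenyl]ethan-1-one | CC(=O)c1c(OCOC)cc(OCc2ccccc2)c(OC)c1OCc1ccccc1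
F5 | step 11 | (2E)-1-[2,4-bis(benzyloxy)-3-methoxy-6-(methoxymethoxy)phenyl]-3-[4-(benzyloxy)phenyl]prop-2-en-1-one | O=C(/C=C/c1ccc(OCc2ccccc2)cc1)c1c(OCOC)cc(OCc2ccccc2)c(OC)c1OCc1ccccc1
F6 | step 11 | [2,4-bis(benzyloxy)-3-methoxy-6-(methoxymethoxy)phenyl][(2R,3S)-3-[4-(benzyloxy)phenyl]oxiran-2-yl]methanone | O=C([C@@H]1O[C@H]1c1ccc(OCc2ccccc2)cc1)c1c(OCOC)cc(OCc2ccccc2)c(OC)c1OCc1ccccc1
F7 | step 13 | (2R,3S,4S)-5,7-bis(benzyloxy)-2-[4-(benzyloxy)phenyl]-4-hydroxy-6-methoxy-3,4-dihydro-2H-chromen-3-yl acetate | COc1c(OCc3ccccc3)cc2c(c1OCc1ccccc1)[C@H](O)[C@H](OC(C)=O)[C@@H](c1ccc(OCc3ccccc3)cc1)O2
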